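The ten-membered carbocycle is disconnected at C6–C7. C6 is an allylic carbinol carbon (next to the E C4=C5 olefin, and the lactone O–CH) and C7 carries the three-carbon branch C11/C12/C13 of the γ-lactone ring, so C6–C7 is the homoallylic-alcohol bond that a [2,3]-Wittig shift makes. In one operation the key step contracts a thirteen-membered C6–O–C13 diallyl ether to the ten-membered ring, forms C6–C7, sets C6 and C7, and leaves the C11=C13 methylene and the C12 oxygen for the lactone. Its precursor is that macrocyclic ether carrying both ring olefins, a ring-cis C7=C11 olefin, the (S)-C8 silyl ether and a C12 silyl ether.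

Key step: step 16

Remark: atoms carry germacrane numbers (ring C1–C10, lactone branch C11–C13); in the target H6 and H7 are cis (cis-fused γ-lactone), the C8 oxygen is trans to the C7–C11 bond and the C11 oxygen lies on the H7 face (6S,7R,8S,11S).
Remark: the sense of induction in step 9 is assigned by analogy with simple alkyl alkynyl ketones; should the carbinol prove to be R, the (R,R) catalyst is used.

Step 1
Reactants: 1 geraniol
Product: 3 geranyl 4-methoxybenzyl ether, via sodium geranoxide 2 (not isolated)
Conditions: NaH, THF, 0 °C; then 4-methoxybenzyl chloride, Bu4NI (cat.), 0 °C → rt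
Reagents that add atoms: 4-methoxybenzyl chloride, COc1ccc(CCl)cc1
Why: Williamson ether synthesis, in which the primary allylic alkoxide should displace the benzylic chloride, gives a C6 protecting group that is later removed oxidatively without touching silyl ethers or an allylic chloride.

Step 2
Reactants: 3 geranyl 4-methoxybenzyl ether
Product: 4 6,7-epoxygeranyl 4-methoxybenzyl ether (racemic)
Conditions: mCPBA, CH2Cl2, −20 → 0 °C
Reagents that add atoms: 3-chloroperbenzoic acid, OOC(=O)c1cccc(Cl)c1
Why: Prilezhaev epoxidation should go to the remote trisubstituted olefin, which is more electron-rich than the olefin next to the allylic ether oxygen; the new stereocentre is racemic and is destroyed in step 3.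

Step 3
Reactants: 4 6,7-epoxygeranyl 4-methoxybenzyl ether
Product: 6 (4E)-6-[(4-methoxybenzyl)oxy]-4-methylhex-4-enal, via vicinal diol 5 (not isolated)
Conditions: H5IO6, THF/Et2O, 0 °C
Reagents that add atoms: none
Why: Periodic acid should hydrolyse the epoxide and cleave the resulting glycol in the same flask (Malaprade-type cleavage), leaving the aldehyde carbon that becomes C1 and the E C4=C5 olefin untouched.

Step 4
Reactants: 6 (4E)-6-[(4-methoxybenzyl)oxy]-4-methylhex-4-enal; 7 ethyltriphenylphosphonium iodide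
Product: 11 (2E,6Z)-7-iodo-3-methylocta-2,6-dien-1-yl 4-methoxybenzyl ether, via ethylidene ylide 8 (not isolated), via iodoethylphosphonium iodide 9 (not isolated), via iodoethylidene ylide 10 (not isolated)
Conditions: 7, n-BuLi, THF, rt; I2, −78 °C; NaN(SiMe3)2, −78 → −20 °C; then 6, −78 °C → rt
Reagents that add atoms: ethyltriphenylphosphonium iodide 7, CC[P+](c1ccccc1)(c1ccccc1)c1ccccc1.[I-]; iodine, II
Why: Wittig olefination with the α-iodo ylide (Stork–Zhao-type iodo-olefination) should give the (Z)-2-iodo-2-alkene, whose iodine, cis to C2, is later replaced by C9 with retention and so fixes the Z C1=C10 geometry.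

Step 5
Reactants: 11 (2E,6Z)-7-iodo-3-methylocta-2,6-dien-1-yl 4-methoxybenzyl ether; 12 oxirane
Product: 14 (3Z,7E)-9-[(4-methoxybenzyl)oxy]-3,7-dimethylnona-3,7-dien-1-ol, via vinyllithium 13 (not isolated)
Conditions: t-BuLi (2 equiv), Et2O, −78 °C; then oxirane, −78 → 0 °C; H2O
Reagents that add atoms: oxirane 12, C1CO1
Why: Iodine–lithium exchange keeps the olefin geometry and the vinyllithium should open oxirane (epoxide ring opening), adding C9 and C8 as a homoallylic alcohol on the Z trisubstituted olefin.

Step 6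
Reactants: 14 (3Z,7E)-9-[(4-methoxybenzyl)oxy]-3,7-dimethylnona-3,7-dien-1-ol
Product: 15 (3Z,7E)-9-[(4-methoxybenzyl)oxy]-3,7-dimethylnona-3,7-dienal
Conditions: Dess–Martin periodinane, pyridine, CH2Cl2, 0 °C; used crude
Reagents that add atoms: none
Why: Dess–Martin oxidation under buffered, non-basic conditions should give the β,γ-unsaturated aldehyde (C8) without moving the C1=C10 olefin into conjugation.

Step 7
Reactants: 15 (3Z,7E)-9-[(4-methoxybenzyl)oxy]-3,7-dimethylnona-3,7-dienal; 16 tert-butyldimethyl(prop-2-yn-1-yloxy)silane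
Product: 18 rac-(6Z,10E)-1-[(tert-butyldimethylsilyl)oxy]-12-[(4-methoxybenzyl)oxy]-6,10-dimethyldodeca-6,10-dien-2-yn-4-ol, via lithium acetylide 17 (not isolated)
Conditions: 16, n-BuLi, THF, −78 °C; then 15, −78 °C; H2O
Reagents that add atoms: tert-butyldimethyl(prop-2-yn-1-yloxy)silane 16, C#CCO[Si](C)(C)C(C)(C)C
Why: 1,2-Addition of the lithium acetylide to the aldehyde at −78 °C (alkynylation) should outrun enolisation and brings in C7, C11 and C12; the C8 carbinol is racemic here and is set in steps 8 and 9.

Step 8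
Reactants: 18 rac-(6Z,10E)-1-[(tert-butyldimethylsilyl)oxy]-12-[(4-methoxybenzyl)oxy]-6,10-dimethyldodeca-6,10-dien-2-yn-4-ol
Product: 19 (6Z,10E)-1-[(tert-butyldimethylsilyl)oxy]-12-[(4-methoxybenzyl)oxy]-6,10-dimethyldodeca-6,10-dien-2-yn-4-one
Conditions: Dess–Martin periodinane, pyridine, CH2Cl2, 0 °C
Reagents that add atoms: none
Why: Dess–Martin oxidation of the propargylic alcohol should give the ynone under neutral conditions, so the skipped C1=C10 olefin stays in place.

Step 9
Reactants: 19 (6Z,10E)-1-[(tert-butyldimethylsilyl)oxy]-12-[(4-methoxybenzyl)oxy]-6,10-dimethyldodeca-6,10-dien-2-yn-4-one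
Product: 20 (4S,6Z,10E)-1-[(tert-butyldimethylsilyl)oxy]-12-[(4-methoxybenzyl)oxy]-6,10-dimethyldodeca-6,10-dien-2-yn-4-ol
Conditions: Ru[(S,S)-TsNCH(Ph)CH(Ph)NH](p-cymene) (cat.), i-PrOH, rt
Reagents that add atoms: none
Why: Noyori asymmetric transfer hydrogenation of an alkyl alkynyl ketone, in which the alkynyl group plays the part of the aryl group, should deliver hydride in neutral 2-propanol to the face that gives the (S)-carbinol at C8.

Step 10
Reactants: 20 (4S,6Z,10E)-1-[(tert-butyldimethylsilyl)oxy]-12-[(4-methoxybenzyl)oxy]-6,10-dimethyldodeca-6,10-dien-2-yn-4-ol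
Product: 22 (2Z,4S,6Z,10E)-1-[(tert-butyldimethylsilyl)oxy]-2-iodo-12-[(4-methoxybenzyl)oxy]-6,10-dimethyldodeca-2,6,10-trien-4-ol, via cyclic vinylalanate 21 (not isolated)
Conditions: NaAlH2(OCH2CH2OMe)2, THF, 0 °C; then I2, −78 → 0 °C; aqueous work-up
Reagents that add atoms: iodine, II
Why: Hydroxyl-directed trans-hydroalumination of the propargylic alcohol puts hydride on C7 and aluminium on C11 in a five-membered alkoxyalanate, and iododealumination with retention should give the vinyl iodide with iodine cis to C8, which fixes the ring-cis C7=C11 geometry.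

Step 11
Reactants: 22 (2Z,4S,6Z,10E)-1-[(tert-butyldimethylsilyl)oxy]-2-iodo-12-[(4-methoxybenzyl)oxy]-6,10-dimethyldodeca-2,6,10-trien-4-ol
Product: 23 C8 triisopropylsilyl ether of 22
Conditions: i-Pr3SiOTf, 2,6-lutidine, CH2Cl2, −78 → 0 °C
Reagents that add atoms: triisopropylsilyl triflate, CC(C)[Si](OS(=O)(=O)C(F)(F)F)(C(C)C)C(C)C
Why: Silylation of the secondary allylic alcohol with the silyl triflate (silyl ether formation) should be clean, and the bulky group stays until step 21 and later screens C13 and biases the faces of C7.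

Step 12
Reactants: 23 C8 triisopropylsilyl ether of 22; 24 (tributylstannyl)methanol
Product: 25 allylic alcohol with a CH2OH group (C13) on C11 cis to C8
Conditions: Pd(PPh3)4 (cat.), 1,4-dioxane, 90 °C
Reagents that add atoms: (tributylstannyl)methanol 24, CCCC[Sn](CCCC)(CCCC)CO
Why: Stille cross-coupling of the vinyl iodide with the hydroxymethylstannane proceeds with retention at C11, so the new C13 hydroxymethyl group should sit cis to C8 and the C12 silyloxymethyl group trans to it.

Step 13
Reactants: 25 allylic alcohol with a CH2OH group (C13) on C11 cis to C8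
Product: 26 C13 allylic chloride
Conditions: PPh3, hexachloroacetone, CH2Cl2, −20 → 0 °C
Reagents that add atoms: hexachloroacetone, ClC(Cl)(Cl)C(=O)C(Cl)(Cl)Cl
Why: Appel-type chlorination of the primary allylic alcohol is neutral and should proceed without allylic transposition or silyl migration, making C13 the electrophile for ring closure.

Step 14
Reactants: 26 C13 allylic chloride
Product: 27 C6 alcohol carrying the C13 chloride
Conditions: DDQ, CH2Cl2/pH 7 buffer, 0 °C
Reagents that add atoms: none
Why: Oxidative cleavage of the 4-methoxybenzyl ether with DDQ is neutral, so the allylic chloride and both silyl ethers should survive while the C6 alcohol is set free.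

Step 15
Reactants: 27 C6 alcohol carrying the C13 chloride
Product: 29 thirteen-membered C6–O–C13 diallyl ether, via sodium alkoxide 28 (not isolated)
Conditions: NaH, Bu4NI (cat.), THF, 50 °C, slow addition of 27 (high dilution)
Reagents that add atoms: none
Why: Intramolecular Williamson etherification, in which the C6 alkoxide should displace the primary allylic chloride at C13 (SN2), closes the thirteen-membered ring; the alkoxide is placed on C6 because a C13 alkoxide could take the silyl group from the neighbouring C12 oxygen and so exchange C12 and C13 and lose the olefin geometry.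

Step 16
Reactants: 29 thirteen-membered C6–O–C13 diallyl ether
Product: 31 ten-membered C6 alcohol with the 2-(silyloxymethyl)vinyl branch on C7, via C6-lithio ether 30 (not isolated)
Conditions: n-BuLi, THF, −78 → −30 °C; then H2O at −30 °C
Reagents that add atoms: none
Why: n-BuLi should remove a proton from C6, whose methylene is flanked only by the C5–H vinyl carbon, while C13 and C12 are screened by the two silyl ethers, and the α-oxy allyl anion then bonds to C7 suprafacially through a five-centre envelope transition state as the O–C13 bond breaks ([2,3]-Wittig sigmatropic rearrangement). The closest known reaction type is the [2,3]-Wittig ring contraction of thirteen-membered diallylic ethers to ten-membered germacrane-type homoallylic alcohols. The ten-membered ring closes by transannular C6–C7 bond formation inside the existing macrocycle (a thirteen-to-ten contraction across the five-atom array C6–O–C13–C11–C7), so no dilution is needed and both ring olefins stay as they are. The C6/C7 relationship (hydroxyl and C8 syn, the later cis ring fusion) follows from the ring-cis C7=C11 geometry with the C5 vinyl group exo in the envelope; the absolute sense at both carbons is set by C8, whose hydrogen lies in the olefin plane to avoid allylic strain with C13, so that C6 adds to the C7 face anti to the bulky C8–O bond. The step needs site selectivity (C6 over C13, whose own [2,3] shift would have to create a quaternary C4) and face selectivity at C7, and the silyl shielding and the C8 stereocentre are what should secure them.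

Step 17
Reactants: 31 ten-membered C6 alcohol with the 2-(silyloxymethyl)vinyl branch on C7
Product: 32 6,12-diol
Conditions: Bu4NF, AcOH, THF, 0 °C
Reagents that add atoms: none
Why: Fluoride cleavage of the primary allylic tert-butyldimethylsilyl ether, buffered with acetic acid so that no alkoxide can start a silyl shift, should be much faster than loss of the hindered secondary triisopropylsilyl ether.

Step 18
Reactants: 32 6,12-diol
Product: 35 cis-fused α-methylene γ-lactone, via hydroxy enal 33 (not isolated), via lactol 34 (not isolated)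
Conditions: TEMPO (cat.), PhI(OAc)2, CH2Cl2, rt
Reagents that add atoms: none
Why: In this TEMPO/PhI(OAc)2 oxidative lactonisation the oxoammonium species should oxidise the primary allylic alcohol much faster than the secondary one, the enal is trapped by the C6 hydroxyl as a lactol, and the lactol is oxidised to the lactone.

Step 19
Reactants: 35 cis-fused α-methylene γ-lactone
Product: 37 11-hydroxy lactone, via C11 hydroperoxide 36 (not isolated)
Conditions: Mn(dpm)3 (cat., dpm = 2,2,6,6-tetramethylheptane-3,5-dionate), PhSiH3, O2 (1 atm), i-PrOH/CH2Cl2, 0 °C; then PPh3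
Reagents that add atoms: dioxygen, O=O
Why: In this Mukaiyama-type hydration by hydrogen-atom transfer the manganese hydride should add H to C13 of the conjugated methylene, which is more reactive than the two isolated trisubstituted olefins, and the planar C11 radical should take up O2 on the convex face of the cis-fused lactone (the H7 face, away from C5 and C8), which sets C11 with the oxygen cis to H7.

Step 20
Reactants: 37 11-hydroxy lactone
Product: 39 11-O-angelate, via lithium alkoxide 38 (not isolated)
Conditions: LiN(SiMe3)2, THF, −78 °C; then angelic anhydride, −78 → 0 °C; H2O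
Reagents that add atoms: angelic anhydride, C/C=C(/C)C(=O)OC(=O)/C(C)=C\C
Why: O-Acylation of the preformed tertiary alkoxide with the anhydride at low temperature, without a nucleophilic catalyst, should esterify C11–OH with retention at C11 and without isomerising the Z acyl group to the tiglate.

Step 21
Reactants: 39 11-O-angelate
Product: 40 8-hydroxy 11-O-angelate
Conditions: HF·pyridine, pyridine, THF, 0 °C → rt
Reagents that add atoms: none
Why: Desilylation with buffered HF·pyridine should remove the secondary silyl ether without forming a C8 alkoxide, so neither a shift of the lactone to O8 nor of the angelate can start.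

Step 22
Reactants: 40 8-hydroxy 11-O-angelate
Product: 41 target (CNP0148966.1)
Conditions: Ac2O, pyridine, DMAP (cat.), CH2Cl2, 0 °C → rt
Reagents that add atoms: acetic anhydride, CC(=O)OC(C)=O
Why: DMAP-catalysed acetylation of the secondary alcohol should complete the target without touching any stereocentre.

Compound list
1 | geraniol, (2E)-3,7-dimethylocta-2,6-dien-1-ol | CC(C)=CCC/C(C)=C/CO | starting material
2 | sodium geranoxide | CC(C)=CCC/C(C)=C/C[O-].[Na+] | intermediate
3 | geranyl 4-methoxybenzyl ether | COc1ccc(cc1)COC/C=C(\C)CCC=C(C)C | intermediate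
4 | 6,7-epoxygeranyl 4-methoxybenzyl ether (racemic at the epoxide) | COc1ccc(cc1)COC/C=C(\C)CCC1OC1(C)C | intermediate
5 | (6E)-8-[(4-methoxybenzyl)oxy]-2,6-dimethyloct-6-ene-2,3-diol (racemic) | COc1ccc(cc1)COC/C=C(\C)CCC(O)C(C)(C)O | intermediate
6 | (4E)-6-[(4-methoxybenzyl)oxy]-4-methylhex-4-enal (CHO carbon is C1) | COc1ccc(cc1)COC/C=C(\C)CCC=O | intermediate
7 | ethyltriphenylphosphonium iodide | CC[P+](c1ccccc1)(c1ccccc1)c1ccccc1.[I-] | starting material
8 | ethylidenetriphenylphosphorane | CC=P(c1ccccc1)(c1ccccc1)c1ccccc1 | intermediate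
9 | (1-iodoethyl)triphenylphosphonium iodide | CC(I)[P+](c1ccccc1)(c1ccccc1)c1ccccc1.[I-] | intermediate
10 | (1-iodoethylidene)triphenylphosphorane | CC(I)=P(c1ccccc1)(c1ccccc1)c1ccccc1 | intermediate
11 | (2E,6Z)-7-iodo-3-methylocta-2,6-dien-1-yl 4-methoxybenzyl ether (iodine on C10, cis to C2) | COc1ccc(cc1)COC/C=C(\C)CC/C=C(/C)I | intermediate
12 | oxirane | C1CO1 | starting material
13 | vinyllithium from 11 (lithium in place of iodine on C10, geometry retained) | COc1ccc(cc1)COC/C=C(\C)CC/C=C(/C)[Li] | intermediate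
14 | (3Z,7E)-9-[(4-methoxybenzyl)oxy]-3,7-dimethylnona-3,7-dien-1-ol | COc1ccc(cc1)COC/C=C(\C)CC/C=C(/C)CCO | intermediate
15 | (3Z,7E)-9-[(4-methoxybenzyl)oxy]-3,7-dimethylnona-3,7-dienal (CHO carbon is C8) | COc1ccc(cc1)COC/C=C(\C)CC/C=C(/C)CC=O | intermediate
16 | tert-butyldimethyl(prop-2-yn-1-yloxy)silane | C#CCO[Si](C)(C)C(C)(C)C | starting material
17 | [3-(tert-butyldimethylsilyloxy)prop-1-yn-1-yl]lithium | [Li]C#CCO[Si](C)(C)C(C)(C)C | intermediate
18 | rac-(6Z,10E)-1-[(tert-butyldimethylsilyl)oxy]-12-[(4-methoxybenzyl)oxy]-6,10-dimethyldodeca-6,10-dien-2-yn-4-ol | COc1ccc(cc1)COC/C=C(\C)CC/C=C(/C)CC(O)C#CCO[Si](C)(C)C(C)(C)C | intermediate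
19 | (6Z,10E)-1-[(tert-butyldimethylsilyl)oxy]-12-[(4-methoxybenzyl)oxy]-6,10-dimethyldodeca-6,10-dien-2-yn-4-one | COc1ccc(cc1)COC/C=C(\C)CC/C=C(/C)CC(=O)C#CCO[Si](C)(C)C(C)(C)C | intermediate
20 | (4S,6Z,10E)-1-[(tert-butyldimethylsilyl)oxy]-12-[(4-methoxybenzyl)oxy]-6,10-dimethyldodeca-6,10-dien-2-yn-4-ol (C8 is S) | COc1ccc(cc1)COC/C=C(\C)CC/C=C(/C)C[C@H](O)C#CCO[Si](C)(C)C(C)(C)C | intermediate
21 | sodium alkoxy(vinyl)alanate: five-membered ring O8–Al–C11=C7–C8, two 2-methoxyethoxy groups on aluminium | COc1ccc(cc1)COC/C=C(\C)CC/C=C(/C)C[C@@H]2O[Al-](OCCOC)(OCCOC)C(CO[Si](C)(C)C(C)(C)C)=C2.[Na+] | intermediate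
22 | (2Z,4S,6Z,10E)-1-[(tert-butyldimethylsilyl)oxy]-2-iodo-12-[(4-methoxybenzyl)oxy]-6,10-dimethyldodeca-2,6,10-trien-4-ol (iodine on C11, cis to C8) | COc1ccc(cc1)COC/C=C(\C)CC/C=C(/C)C[C@H](O)/C=C(\I)CO[Si](C)(C)C(C)(C)C | intermediate
23 | C8 triisopropylsilyl ether of 22 | COc1ccc(cc1)COC/C=C(\C)CC/C=C(/C)C[C@H](O[Si](C(C)C)(C(C)C)C(C)C)/C=C(\I)CO[Si](C)(C)C(C)(C)C | intermediate
24 | (tributylstannyl)methanol | CCCC[Sn](CCCC)(CCCC)CO | starting material
25 | allylic alcohol: CH2OH (C13) on C11 cis to C8, CH2OTBS (C12) trans; (8S)-OTIPS; C6 O-(4-methoxybenzyl) | COc1ccc(cc1)COC/C=C(\C)CC/C=C(/C)C[C@H](O[Si](C(C)C)(C(C)C)C(C)C)/C=C(\CO)CO[Si](C)(C)C(C)(C)C | intermediate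
26 | C13 allylic chloride of 25 | COc1ccc(cc1)COC/C=C(\C)CC/C=C(/C)C[C@H](O[Si](C(C)C)(C(C)C)C(C)C)/C=C(\CCl)CO[Si](C)(C)C(C)(C)C | intermediate
27 | C6 alcohol carrying the C13 chloride | OC/C=C(\C)CC/C=C(/C)C[C@H](O[Si](C(C)C)(C(C)C)C(C)C)/C=C(\CCl)CO[Si](C)(C)C(C)(C)C | intermediate
28 | sodium C6 alkoxide of 27 | [Na+].[O-]C/C=C(\C)CC/C=C(/C)C[C@H](O[Si](C(C)C)(C(C)C)C(C)C)/C=C(\CCl)CO[Si](C)(C)C(C)(C)C | intermediate
29 | thirteen-membered diallyl ether O–C13–C11=C7–C8–C9–C10=C1–C2–C3–C4=C5–C6: E C4=C5, Z C1=C10, C13 cis to C8 across C7=C11, (8S)-OTIPS, CH2OTBS (C12) on C11 | O1C/C(CO[Si](C)(C)C(C)(C)C)=C\[C@@H](O[Si](C(C)C)(C(C)C)C(C)C)C/C(C)=C\CC/C(C)=C/C1 | intermediate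
30 | C6-lithio derivative of 29 | O1C/C(CO[Si](C)(C)C(C)(C)C)=C\[C@@H](O[Si](C(C)C)(C(C)C)C(C)C)C/C(C)=C\CC/C(C)=C/C1[Li] | intermediate
31 | (1(10)Z,4E)-germacra-1(10),4,11(13)-triene-6,8,12-triol 8-O-TIPS 12-O-TBS ether (6S,7S,8S by CIP): 6-OH cis to the C7 branch, 8-O trans to it | O[C@H]1/C=C(\C)CC/C=C(/C)C[C@H](O[Si](C(C)C)(C(C)C)C(C)C)[C@H]1C(=C)CO[Si](C)(C)C(C)(C)C | intermediate
32 | 6,12-diol, 8-O-TIPS | O[C@H]1/C=C(\C)CC/C=C(/C)C[C@H](O[Si](C(C)C)(C(C)C)C(C)C)[C@H]1C(=C)CO | intermediate
33 | 6-hydroxy 12-enal, 8-O-TIPS | O[C@H]1/C=C(\C)CC/C=C(/C)C[C@H](O[Si](C(C)C)(C(C)C)C(C)C)[C@H]1C(=C)C=O | intermediate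
34 | 12,6-lactol (anomers), 8-O-TIPS | C=C1C(O)O[C@H]2/C=C(\C)CC/C=C(/C)C[C@H](O[Si](C(C)C)(C(C)C)C(C)C)[C@H]21 | intermediate
35 | 8-O-TIPS (1(10)Z,4E)-8-hydroxygermacra-1(10),4,11(13)-trien-12,6-olide, cis-fused | C=C1C(=O)O[C@H]2/C=C(\C)CC/C=C(/C)C[C@H](O[Si](C(C)C)(C(C)C)C(C)C)[C@H]21 | intermediate
36 | 11-hydroperoxy-11,13-dihydro lactone, 8-O-TIPS (OOH cis to H7) | OO[C@]1(C)C(=O)O[C@H]2/C=C(\C)CC/C=C(/C)C[C@H](O[Si](C(C)C)(C(C)C)C(C)C)[C@H]21 | intermediate
37 | 11-hydroxy-11,13-dihydro lactone, 8-O-TIPS (OH cis to H7) | O[C@]1(C)C(=O)O[C@H]2/C=C(\C)CC/C=C(/C)C[C@H](O[Si](C(C)C)(C(C)C)C(C)C)[C@H]21 | intermediate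
38 | lithium C11 alkoxide of 37 | [Li+].[O-][C@]1(C)C(=O)O[C@H]2/C=C(\C)CC/C=C(/C)C[C@H](O[Si](C(C)C)(C(C)C)C(C)C)[C@H]21 | intermediate
39 | 11-O-angelate, 8-O-TIPS | C/C=C(/C)C(=O)O[C@]1(C)C(=O)O[C@H]2/C=C(\C)CC/C=C(/C)C[C@H](O[Si](C(C)C)(C(C)C)C(C)C)[C@H]21 | intermediate
40 | 8-hydroxy 11-O-angelate | C/C=C(/C)C(=O)O[C@]1(C)C(=O)O[C@H]2/C=C(\C)CC/C=C(/C)C[C@H](O)[C@H]21 | intermediate
41 | target: (6S,7R,8S,11S,1(10)Z,4E)-8-acetoxy-11-angeloyloxy-11,13-dihydrogermacra-1(10),4-dien-12,6-olide | C/C=C(/C)C(=O)O[C@]1(C)C(=O)O[C@H]2/C=C(\C)CC/C=C(/C)C[C@H](OC(C)=O)[C@H]21 | target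

Total step count: 22. Longest linear sequence: 22 steps, from geraniol 1 to the target 41; the building blocks 7, 12, 16 and 24 are bought.

Steps most likely to fail

Step 16. The base may take a proton at C13 or C12 instead of C6, or the folded transition state may not tell the two faces of C7 apart well enough, so that regioisomeric or diastereomeric ring-contraction products form.

Step 19. The manganese hydride may also attack the ring olefins, or the C11 radical may add across the ring or take up oxygen from the wrong face. The fallback sets out from 35 and separates reduction from oxygenation. Conjugate reduction with NaBH4 in MeOH at 0 °C should give the 11,13-dihydro lactone F1 (C11 epimers, both usable). Deprotonation with KN(SiMe3)2 in THF at −78 °C and oxidation of the enolate with 2-(phenylsulfonyl)-3-phenyloxaziridine should then place the hydroxyl on the convex face and rejoin the route at 37.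

Step 20. Acylation of the hindered tertiary alkoxide may be slow, and the higher temperature then needed can isomerise the angelate to the tiglate. The fallback sets out from 37 and builds the Z double bond on the ester instead of transferring it. The alkoxide 38 is acylated with 2-[bis(2,2,2-trifluoroethoxy)phosphoryl]propanoyl chloride to give the phosphonate ester F2. Still–Gennari olefination of F2 with acetaldehyde (KN(SiMe3)2, 18-crown-6, THF, −78 °C) should give the Z 2-methylbut-2-enoate and rejoin the route at 39.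

Further compounds
F1 | step 19 | 11,13-dihydro lactone, 8-O-TIPS (C11 epimers) | CC1C(=O)O[C@H]2/C=C(\C)CC/C=C(/C)C[C@H](O[Si](C(C)C)(C(C)C)C(C)C)[C@H]21
F2 | step 20 | 11-O-{2-[bis(2,2,2-trifluoroethoxy)phosphoryl]propanoyl} ester of 37 | CC(C(=O)O[C@]1(C)C(=O)O[C@H]2/C=C(\C)CC/C=C(/C)C[C@H](O[Si](C(C)C)(C(C)C)C(C)C)[C@H]21)P(=O)(OCC(F)(F)F)OCC(F)(F)F
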